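The numbers in the tables are calculated with made-up constants, and the scatter is random.

The choice at 1.5 h turns on how much loss the red flask still has ahead and on where Qf stands against Qa.

all flasks: Qa 0.80 M; Qc 1.6 mM

|  | Qb | Qd | remark | time |
|---|---|---|---|---|
| red | 1.2 M | 0.016 M | the very flask that is asked about, followed so far |  |
| amber | 1.2 M | 0.024 M | run made earlier |  |
| flask | 1.20 M | 0.0160 M |  | 1.5 h |

| run | time / min | Qf / % | Qa / % |
|---|---|---|---|
| red | 6.00 | 47.5 | 37.1 |
| red | 8.00 | 47.5 | 33.4 |
| red | 12.0 | 44.3 | 28.6 |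
| red | 20.0 | 38.4 | 25.0 |
| red | 30.0 | 34.3 | 22.8 |
| red | 50.0 | 29.2 | 18.9 |
| red | 80.0 | 29.2 | 18.7 |
| amber | 1.00 | 24.0 | 72.2 |
| amber | 2.50 | 39.5 | 53.6 |
| amber | 3.00 | 42.3 | 49.1 |
| amber | 5.00 | 46.2 | 39.8 |
| amber | 6.00 | 47.3 | 37.2 |
| amber | 8.00 | 47.4 | 32.5 |

(each reading ± 0.5 percentage points)

- Qf, in percent of the Qa first charged, at 1.5 h
- the option that brings most further Qf ("none" if no option brings more than 2 percentage points) (Tuesday's / Sunday's / Thursday's / Friday's / none)
- Qf present, with what was taken out counted in, in percent of the Qa first charged, after Tuesday's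
- Qf present, with what was taken out counted in, in percent of the Qa first charged, after Sunday's

- Tuesday's: at 1.5 h take out 90% of the Qf then present, then wait 1.5 h
- Sunday's: change nothing and wait 1.5 h more
- Thursday's: at 1.5 h add Qb, 50.0% of the amount charged, then wait 1.5 h
- Friday's: at 1.5 h add Qc, 50.0% of the amount charged, then wait 1.5 h

- removed Qf is counted in
- what was read earlier has a scatter of 0.5 percentage points, one standard deviation
- additions bring no volume worth counting

In the first instants, seen in the amber run, Qf reaches 24.0% at 1.00 min, and Qa plus Qf, here called the pool, still stands at 96.2% of the charge. From the middle of the red run to its end, Qf over Qa reads 1.55 at 12.0 min and 1.56 at 80.0 min. The pair looks like a quasi-equilibrium, with Qf at a late share of 60.8% of the pool.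

The loss therefore shows in the pool, which drains pseudo-first-order with a fading constant. That constant reads 0.0203 min⁻¹ from 8.00 min to 20.0 min, then 0.00921 min⁻¹ up to 50.0 min. Its fade, read as Qc dying, is 0.0377 min⁻¹, a half-life of 18.4 min.

At the end, integrating that exponential gives the log fall still to come. The last two readings sit flat, where this curve expects 4.5 percentage points of fall, so this reckoning starts from their mean pool at 65.0 min. The pool then comes to 45.7% at 1.5 h, and Qf to 27.8%. The drain number is 0.782: the natural log of charge over pool at that time.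

Further drain leaves Sunday's near 27.0%. On Tuesday's, the remaining pool returns to the same share, giving 37.6% with the removed Qf counted. If the ratio follows Qb, Thursday's gains 7.2 points. Friday's fresh Qc costs 10 points. This reckoning picks Tuesday's.

The forecast gave 29.2%, 29.2% after Tuesday's, 29.2% after Sunday's, and best none, reading the flat end as “abrupt catalyst death”.

The flask gives 27.5%, 36.2% after Tuesday's and 25.9% after Sunday's. The best option is Tuesday's, at 8.7 points, against 4.2 points for Thursday's and −8.3 points for Friday's.

    Qa + Qb ⇌ Qg (K = 22.0 M⁻¹, k = 0.00300 M⁻¹ min⁻¹)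
    Qa + Qd → Qh (k = 5.50 M⁻¹ min⁻¹)
    Qa + Qb ⇌ Qf (K = 2.70 M⁻¹, k = 0.280 M⁻¹ min⁻¹)
    Qf + Qc ⇌ Qg + Qc, rate k4*[Qc]*[Qf] forward; the back reaction follows from the equilibrium constant (k = 41.0 M⁻¹ min⁻¹)
    Qc → Qe (k = 0.0450 min⁻¹)

The forecast and the flask part on Tuesday's, 29.2% against 36.2%. The Qa and Qf of this flask at 90.0 min give a drain number of 0.786. The neighbouring flask holds 6.4 × 10⁻⁴ M of Qc, 0.400 of the charge in the red flask. Scaling the drain number with Qc gives 0.313, hence a pool of 73.1% and, at the same share, Qf of 44.4%. At 90.0 min, the neighbouring flask holds a pool of 67.0% and Qf of 41.9%.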